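## Retrosynthetic overview

1. Feature: the cycloheptane C1/C5/C6/C7/C8/C9/C10 has a tertiary carbinol C1 flanked by oxygenated C5 and by C10, whose methyl is cis to the C1 oxygen. This is the pattern of an 8-oxabicyclo[3.2.1]oct-3-en-2-one in which the C1 oxygen is tied to C8 as the bridge.
2. Late stage: the C5 angelate is installed and the C4 silyl ether removed last; the C2 ketone comes from the C2≡C3 alkyne; the C8/C9 methylenes come from a C8=C9 alkene formed by reductive loss of a C9 sulfonyl group with cleavage of the C8–O bridge.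
3. The γ-lactone (O–C6, C7–C11) comes from exo Michael addition of a propionate unit at C7 of the bicyclic enone, then exo hydroboration of the resulting C5=C6 silyl enol ether, which sets C5 and C6.
4. Key disconnection: C1–C10 and C8–C9, by [5+2] cycloaddition of a 2-alkynyl-3-oxidopyrylium (from furfural and (R)-but-3-yn-2-ol via Achmatowicz rearrangement) with (E)-prop-1-enyl p-tolyl sulfoxide.
5. Ring order: pyranone, then the oxygen-bridged seven-membered carbocycle (step 6), then the γ-lactone (step 10), then opening of the bridge to the monocyclic cycloheptane (step 11).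

Key step: step 6

Remark: locants follow the target (ring C1, C5–C10; chain C2–C4 with methyl C15; lactone C11–C13; C14 on C10); "exo" is the face of the bridging oxygen; TBS = tert-butyldimethylsilyl; the resolved menthyl p-toluenesulfinate is taken as a purchased starting material.

## Route

Step 1
Reactants: 1 (R)-but-3-yn-2-ol
Product: 2 (R)-tert-butyl(but-3-yn-2-yloxy)dimethylsilane
Conditions: TBSCl, imidazole, DMF, 0 → 25 °C
Reagents that add atoms: tert-butyldimethylsilyl chloride, CC(C)(C)[Si](C)(C)Cl
Why: Standard imidazole-mediated silylation of the secondary propargylic alcohol, which leaves the chiral-pool C4 stereocentre untouched.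

Step 2
Reactants: 2 (R)-tert-butyl(but-3-yn-2-yloxy)dimethylsilane; 3 furfural
Product: 5 (4R)-4-(tert-butyldimethylsilyloxy)-1-(furan-2-yl)pent-2-yn-1-ol, via lithium acetylide 4 (not isolated)
Conditions: n-BuLi, THF, −78 °C; then 3, −78 → 0 °C; H2O
Reagents that add atoms: none
Why: Deprotonation of the terminal alkyne and 1,2-addition of the acetylide to the aldehyde give the furyl propargylic carbinol; its new carbinol centre forms unselectively, which is immaterial because that carbon becomes the sp2 C1 of the ylide in step 6.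

Step 3
Reactants: 5 (4R)-4-(tert-butyldimethylsilyloxy)-1-(furan-2-yl)pent-2-yn-1-ol
Product: 6 6-hydroxy-2-[(3R)-3-(tert-butyldimethylsilyloxy)but-1-ynyl]-2H-pyran-3(6H)-one
Conditions: NBS, NaHCO3, THF/H2O 4:1, 0 °C
Reagents that add atoms: water, O
Why: Achmatowicz rearrangement, in which bromonium-induced oxidative opening of the furan and closure of the carbinol oxygen onto the unmasked aldehyde carbon give the hydroxypyranone, the alkyne and silyl ether being inert to buffered NBS; both ring stereocentres are transient.

Step 4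
Reactants: 6 6-hydroxy-2-[(3R)-3-(tert-butyldimethylsilyloxy)but-1-ynyl]-2H-pyran-3(6H)-one
Product: 7 6-acetoxy-2-[(3R)-3-(tert-butyldimethylsilyloxy)but-1-ynyl]-2H-pyran-3(6H)-one
Conditions: Ac2O, pyridine, CH2Cl2, 0 °C
Reagents that add atoms: acetic anhydride, CC(=O)OC(C)=O
Why: O-acetylation of the lactol installs the leaving group for ylide formation, and pyridine at 0 °C without a stronger base should not remove the acidic C–H between ketone and alkyne prematurely.

Step 5
Reactants: 8 (E)-1-bromoprop-1-ene; 9 menthyl 4-methylbenzenesulfinate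
Product: 12 (E)-1-methyl-4-(prop-1-enylsulfinyl)benzene, via (E)-prop-1-enyllithium 10 (not isolated), via (E)-prop-1-enylmagnesium bromide 11 (not isolated)
Conditions: t-BuLi (2 equiv), Et2O, −78 °C; MgBr2·OEt2, −78 → 0 °C; then 9, toluene/THF, −40 → 0 °C; H2O
Reagents that add atoms: none
Why: Andersen sulfoxide synthesis, in which bromine–lithium exchange with retention of the (E) geometry, transmetallation to the Grignard reagent and substitution at sulfur with inversion turn the resolved sulfinate into the sulfoxide as a single enantiomer.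

Step 6
Reactants: 7 6-acetoxy-2-[(3R)-3-(tert-butyldimethylsilyloxy)but-1-ynyl]-2H-pyran-3(6H)-one; 12 (E)-1-methyl-4-(prop-1-enylsulfinyl)benzene (enantiomer that gives the required 1R,5S,6S,7R bicycle)
Product: 14 (1R,5S,6S,7R)-1-[(3R)-3-(tert-butyldimethylsilyloxy)but-1-ynyl]-7-methyl-6-(p-tolylsulfinyl)-8-oxabicyclo[3.2.1]oct-3-en-2-one (7-exo-methyl; 6-endo-sulfinyl), via 2-alkynylpyrylium-3-olate 13 (not isolated)
Conditions: 12 (4 equiv), Et3N (1.5 equiv), CH2Cl2, 25 °C, 7 added over 12 h
Reagents that add atoms: none
Why: Triethylamine removes the doubly activated C–H of 7 and acetate leaves, so both pyranone stereocentres vanish in the planar oxidopyrylium 13, which adds suprafacially as a five-atom dipole across the sulfinyl-activated alkene in a concerted thermal [5+2] cycloaddition; the closest known reactions are the additions of acetoxypyranone-derived oxidopyrylium ylides to acrylates, enones and vinyl sulfones, and sulfinyl-directed face selection is known for tethered pyrone–alkene [5+2] reactions. The seven-membered carbocycle C1–C5–C6–C7–C8–C9–C10 closes by intermolecular annulation, with C1–C10 and C8–C9 forming on one face of the ylide so that the former ring oxygen remains as the one-atom C1–O–C8 bridge. Regiochemistry follows polarity: the enolate-like carbon next to the oxide (C1) bonds to the β-carbon of the vinyl sulfoxide (C10) and the oxocarbenium-like terminus (C8) to the sulfur-bearing carbon (C9). The trans relation of C9 and C10 is carried over from the (E)-alkene, and an endo sulfinyl group places the C10 methyl exo, cis to the bridging oxygen on C1. The absolute sense at C1, C8, C9 and C10 is set by sulfur: in the S=O/C=C s-cis conformer of the sulfoxide the ylide should approach the alkene face that carries the sulfur lone pair, away from the p-tolyl group. The step needs regio-, endo and facial selectivity together and a cycloaddition faster than ylide dimerisation; slow addition of 7 to excess, recoverable 12 addresses the rate, and since every isomer is a diastereomer (sulfur and C4 stereocentres) the wanted adduct can be purified to a single stereoisomer.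

Step 7
Reactants: 14 the sulfinyl cycloadduct
Product: 15 (1R,5S,6S,7R)-1-[(3R)-3-(tert-butyldimethylsilyloxy)but-1-ynyl]-7-methyl-6-(p-tolylsulfonyl)-8-oxabicyclo[3.2.1]oct-3-en-2-one
Conditions: mCPBA (1.2 equiv), CH2Cl2, 0 → 25 °C
Reagents that add atoms: 3-chloroperbenzoic acid, OOC(=O)c1cccc(Cl)c1
Why: Peracid oxidation of the sulfoxide to the sulfone (the electron-poor enone and the alkyne do not react) removes the thermally labile sulfinyl group once its stereocontrolling role is over and provides the group needed for the bridge opening in step 11.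

Step 8
Reactants: 16 methyl propanoate
Product: 18 (E)-1-methoxy-1-(trimethylsilyloxy)prop-1-ene, via lithium ester enolate 17 (not isolated)
Conditions: LiN(i-Pr)2, THF, −78 °C; Me3SiCl, −78 → 25 °C; distillation
Reagents that add atoms: chlorotrimethylsilane, C[Si](C)(C)Cl
Why: Kinetic ester enolisation and O-silylation give the silyl ketene acetal, whose geometry is of no consequence because C11 is corrected in step 12.

Step 9
Reactants: 15 the sulfonyl enone; 18 (E)-1-methoxy-1-(trimethylsilyloxy)prop-1-ene
Product: 19 C5 trimethylsilyl enol ether (C5=C6) carrying exo CH(CH3)CO2Me at C7 (C11 epimers)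
Conditions: 18 (2 equiv), Me3SiOTf (10 mol%), CH2Cl2, −78 °C; Et3N; filtration through Florisil
Reagents that add atoms: none
Why: Mukaiyama–Michael addition in which the ketene acetal attacks C7 on the exo face (the endo face is shielded by the two-carbon bridge and its C9 sulfonyl group), so that C11 ends cis to the bridging oxygen, and silyl transfer delivers the C5=C6 enol ether directly; C11 forms as an epimer mixture that is converged in step 12.

Step 10
Reactants: 19 the C5 silyl enol ether
Product: 22 bicyclic γ-lactone alcohol (C5 hydroxyl endo; O–C6 and C7–C11 exo; C11 epimers), via C6 alkylborane 20 (not isolated), via trans-5,6-diol methyl ester 21 (not isolated)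
Conditions: BH3·THF (1.5 equiv), THF, −20 → 0 °C; 30% H2O2, aq. NaOAc, 0 °C; then PPTS, MeOH/toluene 1:10, 40 °C
Reagents that add atoms: hydrogen peroxide, OO
Why: Hydroboration–oxidation of a silyl enol ether, in which BH3 adds syn across C5=C6 from the exo face with boron at C6 and hydrogen at C5, so that oxidation with retention gives the exo C6 hydroxyl and the endo C5 oxygen in one operation, and the C6 hydroxyl then closes the γ-lactone onto the cis C7 side chain (only the cis fusion is possible on the rigid bicycle); the electron-rich enol ether should react before the hindered C2≡C3 alkyne, which is flanked by two C–O bonds.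

Step 11
Reactants: 22 the bicyclic γ-lactone alcohol
Product: 23 monocyclic cyclohept-8-ene diol lactone (C1 and C5 hydroxyls free; C11 epimers)
Conditions: SmI2 (6 equiv), HMPA, THF, −20 → 25 °C
Reagents that add atoms: none
Why: Julia-type reductive elimination in which electron transfer cleaves the C9–sulfonyl bond and the C9 organosamarium expels the strained bridging alkoxide from C8, which frees the tertiary C1 hydroxyl and leaves the C8=C9 alkene without touching C1, C5, C6, C7 or C10.

Step 12
Reactants: 23 the cycloheptene diol lactone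
Product: 25 cycloheptene diol lactone as a single C11 epimer (11-H cis to 6-H and 7-H), via trilithium enolate 24 (not isolated)
Conditions: LiN(i-Pr)2 (3.5 equiv), THF, −78 → −40 °C; 2,6-di-tert-butyl-4-methylphenol, −78 °C
Reagents that add atoms: none
Why: Kinetic protonation of a lactone enolate, in which the bulky phenol protonates the planar C11 enolate of the cis-fused lactone on its convex face (that of 6-H and 7-H), which places the C13 methyl on the concave face as in the target and converges both C11 epimers.

Step 13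
Reactants: 25 the C11-defined diol lactone
Product: 28 C2 ketone (1,5-dihydroxy-2-oxo-4-silyloxy chain compound with C8=C9), via C5 dimethylsilyl ether 26 (not isolated), via cyclic alkenylsiloxane 27 (not isolated)
Conditions: (HMe2Si)2NH, 25 °C; Pt2[(CH2=CHSiMe2)2O]3 (1 mol%, zerovalent platinum), THF, 25 °C; 30% H2O2, KF, KHCO3, THF/MeOH, 0 → 25 °C
Reagents that add atoms: hydrogen peroxide, OO
Why: Tethered hydrosilylation followed by Tamao–Fleming oxidation, in which the C5–O–SiMe2H group (cis to the alkynyl chain) adds syn across C2≡C3 in the 5-exo-dig mode so that silicon can only reach C2, and oxidation of the C2–Si bond gives the C2 ketone with C3 as CH2; no stereocentre is formed, and a limited excess of peroxide at low temperature protects the α-ketol.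

Step 14
Reactants: 28 the C2 ketone
Product: 29 8,9-dihydro derivative of 28 (saturated cycloheptane)
Conditions: H2 (1 atm), Pd/C (10% Pd on carbon), EtOAc, 25 °C
Reagents that add atoms: none
Why: Heterogeneous catalytic hydrogenation of the cis-disubstituted ring alkene turns C8 and C9 into methylenes without forming a stereocentre, the ketone, lactone and silyl ether being inert.

Step 15
Reactants: 29 the saturated diol; 30 angelic acid
Product: 32 5-O-angeloyl derivative of 29, via angelic 2,4,6-trichlorobenzoic anhydride 31 (not isolated)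
Conditions: 30 (3 equiv), 2,4,6-trichlorobenzoyl chloride, Et3N, toluene, 25 °C; then 29, 75 °C
Reagents that add atoms: none
Why: Yamaguchi-type acylation with the preformed mixed anhydride and no nucleophilic catalyst, conditions developed to transfer the angeloyl group without Z-to-E isomerisation; only the secondary C5 hydroxyl reacts, since the C1 hydroxyl is tertiary and C4–O is silylated.

Step 16
Reactants: 32 the silylated angelate
Product: 33 target CNP0321985.1
Conditions: HF·pyridine, pyridine, THF, 0 → 25 °C
Reagents that add atoms: none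
Why: Fluoride-mediated cleavage of the secondary silyl ether under buffered acidic conditions, which should leave the angelate, the lactone and the β-hydroxy ketone intact.

## Compound list

1 | (R)-but-3-yn-2-ol | C[C@@H](O)C#C | starting material
2 | (R)-tert-butyl(but-3-yn-2-yloxy)dimethylsilane | C[C@@H](O[Si](C)(C)C(C)(C)C)C#C | intermediate
3 | furfural | O=Cc1ccco1 | starting material
4 | lithium (3R)-3-(tert-butyldimethylsilyloxy)but-1-ynide | [Li]C#C[C@@H](C)O[Si](C)(C)C(C)(C)C | intermediate (not isolated)
5 | (4R)-4-(tert-butyldimethylsilyloxy)-1-(furan-2-yl)pent-2-yn-1-ol (both C1 epimers) | OC(c1ccco1)C#C[C@@H](C)O[Si](C)(C)C(C)(C)C | intermediate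
6 | 6-hydroxy-2-[(3R)-3-(tert-butyldimethylsilyloxy)but-1-ynyl]-2H-pyran-3(6H)-one (ring diastereomers) | OC1C=CC(=O)C(C#C[C@@H](C)O[Si](C)(C)C(C)(C)C)O1 | intermediate
7 | 6-acetoxy-2-[(3R)-3-(tert-butyldimethylsilyloxy)but-1-ynyl]-2H-pyran-3(6H)-one (ring diastereomers, all converge) | CC(=O)OC1C=CC(=O)C(C#C[C@@H](C)O[Si](C)(C)C(C)(C)C)O1 | intermediate
8 | (E)-1-bromoprop-1-ene | C/C=C/Br | starting material
9 | menthyl 4-methylbenzenesulfinate (one enantiomer of the crystalline diastereomer; this ester and the sulfinyl group of 12 and 14 are drawn without stereodescriptors) | CC1CCC(C(C1)OS(=O)c2ccc(C)cc2)C(C)C | starting material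
10 | (E)-prop-1-enyllithium | C/C=C/[Li] | intermediate (not isolated)
11 | (E)-prop-1-enylmagnesium bromide | C/C=C/[Mg]Br | intermediate (not isolated)
12 | (E)-1-methyl-4-(prop-1-enylsulfinyl)benzene | C/C=C/S(=O)c1ccc(C)cc1 | intermediate
13 | 2-[(3R)-3-(tert-butyldimethylsilyloxy)but-1-ynyl]pyrylium-3-olate | [O-]c1ccc[o+]c1C#C[C@@H](C)O[Si](C)(C)C(C)(C)C | intermediate (not isolated)
14 | (1R,5S,6S,7R)-1-[(3R)-3-(tert-butyldimethylsilyloxy)but-1-ynyl]-7-exo-methyl-6-endo-(p-tolylsulfinyl)-8-oxabicyclo[3.2.1]oct-3-en-2-one | O=C1C=C[C@H]2[C@@H](S(=O)c3ccc(C)cc3)[C@H](C)[C@@]1(O2)C#C[C@@H](C)O[Si](C)(C)C(C)(C)C | intermediate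
15 | (1R,5S,6S,7R)-1-[(3R)-3-(tert-butyldimethylsilyloxy)but-1-ynyl]-7-exo-methyl-6-endo-(p-tolylsulfonyl)-8-oxabicyclo[3.2.1]oct-3-en-2-one | O=C1C=C[C@H]2[C@@H](S(=O)(=O)c3ccc(C)cc3)[C@H](C)[C@@]1(O2)C#C[C@@H](C)O[Si](C)(C)C(C)(C)C | intermediate
16 | methyl propanoate | CCC(=O)OC | starting material
17 | lithium enolate of methyl propanoate | [Li]OC(OC)=CC | intermediate (not isolated)
18 | (E)-1-methoxy-1-(trimethylsilyloxy)prop-1-ene | C/C=C(/O[Si](C)(C)C)OC | intermediate
19 | C5 trimethylsilyl enol ether of the Michael adduct: exo CH(CH3)CO2Me at C7, endo sulfonyl at C9, exo methyl at C10 (C11 epimers) | C[Si](C)(C)OC1=C[C@H](C(C)C(=O)OC)[C@H]2[C@@H](S(=O)(=O)c3ccc(C)cc3)[C@H](C)[C@@]1(O2)C#C[C@@H](C)O[Si](C)(C)C(C)(C)C | intermediate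
20 | C6-exo alkylborane with endo C5 trimethylsilyloxy group (C11 epimers) | C[Si](C)(C)O[C@H]1[C@H](B)[C@H](C(C)C(=O)OC)[C@H]2[C@@H](S(=O)(=O)c3ccc(C)cc3)[C@H](C)[C@@]1(O2)C#C[C@@H](C)O[Si](C)(C)C(C)(C)C | intermediate (not isolated)
21 | trans-5,6-diol methyl ester (C5–OH endo, C6–OH exo; C11 epimers) | O[C@H]1[C@H](O)[C@H](C(C)C(=O)OC)[C@H]2[C@@H](S(=O)(=O)c3ccc(C)cc3)[C@H](C)[C@@]1(O2)C#C[C@@H](C)O[Si](C)(C)C(C)(C)C | intermediate (not isolated)
22 | bicyclic γ-lactone alcohol: C5–OH endo, 6,12-olide cis-fused on the exo face, C9 sulfonyl endo, C10 methyl exo (C11 epimers) | O[C@H]1[C@@H]2OC(=O)C(C)[C@@H]2[C@H]3[C@@H](S(=O)(=O)c4ccc(C)cc4)[C@H](C)[C@@]1(O3)C#C[C@@H](C)O[Si](C)(C)C(C)(C)C | intermediate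
23 | monocyclic cyclohept-8-ene diol lactone: C1–OH, O–C6, C7–C11 and C10 methyl on one face, C5–OH and the alkynyl chain on the other (C11 epimers) | O[C@H]1[C@@H]2OC(=O)C(C)[C@@H]2C=C[C@H](C)[C@@]1(O)C#C[C@@H](C)O[Si](C)(C)C(C)(C)C | intermediate
24 | trilithium salt of 23 (C1 and C5 alkoxides, C11 lactone enolate) | [Li]O[C@H]1[C@@H]2OC(O[Li])=C(C)[C@@H]2C=C[C@H](C)[C@@]1(O[Li])C#C[C@@H](C)O[Si](C)(C)C(C)(C)C | intermediate (not isolated)
25 | cyclohept-8-ene diol lactone, single C11 epimer (11-H cis to 6-H and 7-H) | O[C@H]1[C@@H]2OC(=O)[C@H](C)[C@@H]2C=C[C@H](C)[C@@]1(O)C#C[C@@H](C)O[Si](C)(C)C(C)(C)C | intermediate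
26 | C5 dimethylsilyl (Si–H) ether of 25 | C[SiH](C)O[C@H]1[C@@H]2OC(=O)[C@H](C)[C@@H]2C=C[C@H](C)[C@@]1(O)C#C[C@@H](C)O[Si](C)(C)C(C)(C)C | intermediate (not isolated)
27 | cyclic alkenylsiloxane (O5–SiMe2–C2 five-membered ring, exocyclic C2=C3) | C[Si]1(C)O[C@H]2[C@@H]3OC(=O)[C@H](C)[C@@H]3C=C[C@H](C)[C@@]2(O)/C1=C\[C@@H](C)O[Si](C)(C)C(C)(C)C | intermediate (not isolated)
28 | C2 ketone: 1,5-dihydroxy, 2-oxo, (4R)-4-silyloxy chain, C8=C9, 6,12-olide | O[C@H]1[C@@H]2OC(=O)[C@H](C)[C@@H]2C=C[C@H](C)[C@@]1(O)C(=O)C[C@@H](C)O[Si](C)(C)C(C)(C)C | intermediate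
29 | 8,9-dihydro derivative of 28 | O[C@H]1[C@@H]2OC(=O)[C@H](C)[C@@H]2CC[C@H](C)[C@@]1(O)C(=O)C[C@@H](C)O[Si](C)(C)C(C)(C)C | intermediate
30 | angelic acid ((Z)-2-methylbut-2-enoic acid) | C/C=C(/C)C(=O)O | starting material
31 | angelic 2,4,6-trichlorobenzoic anhydride | C/C=C(/C)C(=O)OC(=O)c1c(Cl)cc(Cl)cc1Cl | intermediate (not isolated)
32 | 5-O-angeloyl derivative of 29 (C4 silyl ether) | C/C=C(/C)C(=O)O[C@H]1[C@@H]2OC(=O)[C@H](C)[C@@H]2CC[C@H](C)[C@@]1(O)C(=O)C[C@@H](C)O[Si](C)(C)C(C)(C)C | intermediate
33 | CNP0321985.1 | C/C=C(/C)C(=O)O[C@H]1[C@@H]2OC(=O)[C@H](C)[C@@H]2CC[C@H](C)[C@@]1(O)C(=O)C[C@@H](C)O | target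

## Step count and risks

Total: 16 steps. Longest linear sequence: 14 steps (steps 1–4, 6, 7, 9–16); steps 5 and 8 are side branches.

Steps most likely to fail:

- **Step 6.** The ylide may dimerise faster than it adds to the weakly activated β-methyl vinyl sulfoxide, or the sulfinyl group may give poor endo or facial control. Fallback: oxidise 12 with mCPBA to the more electron-poor (E)-1-methyl-4-(prop-1-enylsulfonyl)benzene F1, a dipolarophile of the vinyl sulfone class known to trap oxidopyrylium ylides. Cycloaddition of 7 with F1 (Et3N, CH2Cl2 or MeCN, 25–60 °C) should give sulfone 15 directly, together with the diastereomer that has the mirror-image bicycle F2. The two differ in the relation of the bicycle to the C4 stereocentre and would be separated by chromatography or crystallisation. The route is rejoined at 15 and step 7 is skipped.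

- **Step 10.** The borane may attack the C2≡C3 alkyne in competition with the enol ether. Fallback: mask the alkyne first. Treating 19 with Co2(CO)8 (CH2Cl2, 25 °C) should give the hexacarbonyldicobalt alkyne complex of 19 F3, the classical alkyne protection against hydroboration. The same hydroboration, oxidation and lactonisation then lead to the hexacarbonyldicobalt complex of 22 F4. Oxidative decomplexation with Fe(NO3)3·9H2O (EtOH, 0 °C) releases 22, where the route is rejoined.

- **Step 11.** The C9 carbanion may be protonated, or the C9 radical may abstract hydrogen, before the alkoxide is expelled, so that the sulfone is lost while the bridge stays closed. Fallback: separate the two events. Treating 22 with LiN(i-Pr)2 (3.5 equiv, THF, −78 °C) should open the bridge by E1cB elimination from the α-sulfonyl carbanion and give the C8=C9 vinyl sulfone diol F5. Reductive desulfonylation of the vinyl sulfone with sodium amalgam (Na2HPO4, MeOH/THF, −20 °C) then gives 23, where the route is rejoined.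

## Further compounds

F1 | step 6 | (E)-1-methyl-4-(prop-1-enylsulfonyl)benzene | C/C=C/S(=O)(=O)c1ccc(C)cc1
F2 | step 6 | diastereomer of 15 with the enantiomeric bicycle (1S,5R,6R,7S; chain still 3R) | O=C1C=C[C@@H]2[C@H](S(=O)(=O)c3ccc(C)cc3)[C@@H](C)[C@]1(O2)C#C[C@@H](C)O[Si](C)(C)C(C)(C)C
F3 | step 10 | hexacarbonyldicobalt complex of the C2≡C3 alkyne of 19 | C[Si](C)(C)OC1=C[C@H](C(C)C(=O)OC)[C@H]2[C@@H](S(=O)(=O)c3ccc(C)cc3)[C@H](C)[C@@]1(O2)[C]45[C]6([C@@H](C)O[Si](C)(C)C(C)(C)C)[Co]4(=C=O)(=C=O)(=C=O)[Co]56(=C=O)(=C=O)=C=O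
F4 | step 10 | hexacarbonyldicobalt complex of the C2≡C3 alkyne of 22 | O[C@H]1[C@@H]2OC(=O)C(C)[C@@H]2[C@H]3[C@@H](S(=O)(=O)c4ccc(C)cc4)[C@H](C)[C@@]1(O3)[C]56[C]7([C@@H](C)O[Si](C)(C)C(C)(C)C)[Co]5(=C=O)(=C=O)(=C=O)[Co]67(=C=O)(=C=O)=C=O
F5 | step 11 | C8=C9 vinyl sulfone diol lactone (9-p-tolylsulfonyl; C11 epimers) | O[C@H]1[C@@H]2OC(=O)C(C)[C@@H]2C=C(S(=O)(=O)c3ccc(C)cc3)[C@H](C)[C@@]1(O)C#C[C@@H](C)O[Si](C)(C)C(C)(C)C
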